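## Retrosynthetic overview

1. Target 30 ⇐ global hydrogenolysis of decabenzyl ether 29 (every OH as OBn except the ring-D 4-OH, which is already free).
2. The three Ar–O–Ar bonds ⇐ iterative Cu-catalysed coupling of a di-ortho-benzyloxy phenol with a CHO-activated aryl bromide; each CHO is then turned into the next phenol by Baeyer–Villiger oxidation (A→B→C→D).
3. Rings B, C and D ⇐ one monomer, 4-bromo-2,6-bis(benzyloxy)benzaldehyde 13; the fifth oxygen of ring B enters as an ortho-CHO (in 18) that first activates the coupling.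
4. Ring A phenol 11 ⇐ phloroglucinol 6 ⇐ de novo ring synthesis: crossed intermolecular Claisen condensation of diethyl malonate 1 with diethyl 3-oxopentanedioate 2, then Dieckmann closure and aromatisation.
5. Ring order: ring A is the only ring constructed (first, steps 1–2); rings B, C, D are attached in that order as preformed arenes.

Assumption: the target has no stereogenic element (it is achiral), so no stereocontrol is needed and "single enantiomer" does not apply.

## Route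

Step 1
Reactants: 1 diethyl malonate; 2 diethyl 3-oxopentanedioate (diethyl acetonedicarboxylate)
Product: 4 diethyl 2,4,6-trihydroxybenzene-1,3-dicarboxylate, via acyclic diketo triester 3 (not isolated)
Conditions: NaOEt (2.2 equiv), EtOH, 1 in slight excess, 2 added slowly, reflux; EtOH distilled off, 130–140 °C; then 2 M HCl
Reagents that add atoms: none
Why: Intermolecular Claisen condensation of the enolate of 2 with an ester carbonyl of 1 joins the C3 and C5 fragments, and Dieckmann cyclisation with irreversible aromatisation to the phloroglucinolate salt drives the equilibria (attack in the opposite sense leads to the same arene); no stereocentre is formed.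

Step 2
Reactants: 4 diethyl 2,4,6-trihydroxybenzene-1,3-dicarboxylate
Product: 6 phloroglucinol (benzene-1,3,5-triol), via dicarboxylic acid 5 (not isolated)
Conditions: aq. KOH, reflux, N2; then conc. HCl to pH 1, 90 °C
Reagents that add atoms: none
Why: Ester saponification followed by decarboxylation, which is easy because each acid is a vinylogous β-keto acid of the triketo tautomer.

Step 3
Reactants: 6 phloroglucinol
Product: 8 2,4,6-trihydroxybenzaldehyde, via iminium chloride 7 (not isolated)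
Conditions: POCl3, DMF, EtOAc, 0 °C → rt; then H2O, 80 °C
Reagents that add atoms: N,N-dimethylformamide CN(C)C=O; water O
Why: Vilsmeier–Haack formylation of the very electron-rich ring stops at mono-substitution because the iminium salt deactivates the ring (and precipitates).

Step 4
Reactants: 8 2,4,6-trihydroxybenzaldehyde
Product: 9 2,4,6-tris(benzyloxy)benzaldehyde
Conditions: BnBr (3.6 equiv), K2CO3, DMF, 70 °C
Reagents that add atoms: benzyl bromide BrCc1ccccc1
Why: Williamson etherification; the formyl group lowers ring nucleophilicity so O-benzylation beats C-benzylation, and excess reagent with heat alkylates the two H-bonded ortho hydroxyls.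

Step 5
Reactants: 9 2,4,6-tris(benzyloxy)benzaldehyde
Product: 11 2,4,6-tris(benzyloxy)phenol, via aryl formate 10 (not isolated)
Conditions: mCPBA, CH2Cl2, 0 °C → rt; then K2CO3 (cat.), MeOH, rt, Ar
Reagents that add atoms: mCPBA OOC(=O)c1cccc(Cl)c1
Why: Baeyer–Villiger (Dakin-type) oxidation in which the electron-rich 2,4,6-trialkoxyaryl group migrates, then methanolysis of the formate.

Step 6
Reactants: 12 4-bromo-2,6-difluorobenzaldehyde
Product: 13 4-bromo-2,6-bis(benzyloxy)benzaldehyde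
Conditions: BnOH (2.4 equiv), NaH, THF/DMF, 0 → 50 °C
Reagents that add atoms: benzyl alcohol OCc1ccccc1
Why: Double SNAr of the two ortho fluorides activated by the formyl group; fluoride leaves far faster than bromide, and the ring is deactivated once two alkoxy groups are in, so the bromide survives.

Step 7
Reactants: 13 4-bromo-2,6-bis(benzyloxy)benzaldehyde
Product: 15 4-bromo-2,6-bis(benzyloxy)phenol, via aryl formate 14 (not isolated)
Conditions: mCPBA, CH2Cl2, rt; then K2CO3 (cat.), MeOH, rt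
Reagents that add atoms: mCPBA OOC(=O)c1cccc(Cl)c1
Why: Baeyer–Villiger oxidation with migration of the 2,6-dialkoxyaryl group, then formate methanolysis.

Step 8
Reactants: 15 4-bromo-2,6-bis(benzyloxy)phenol
Product: 16 1,3-bis(benzyloxy)-5-bromo-2-(methoxymethoxy)benzene
Conditions: NaH, MOMCl, DMF, 0 °C → rt
Reagents that add atoms: chloromethyl methyl ether COCCl
Why: O-alkylation of the hindered phenoxide gives a MOM acetal that is orthogonal to benzyl ethers and stable to base, LDA, Cu catalysis and peracid.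

Step 9
Reactants: 16 1,3-bis(benzyloxy)-5-bromo-2-(methoxymethoxy)benzene
Product: 18 2,4-bis(benzyloxy)-6-bromo-3-(methoxymethoxy)benzaldehyde, via aryllithium 17 (not isolated)
Conditions: LDA (1.15 equiv), THF, −78 °C; DMF, −78 → −40 °C; aq. NH4Cl
Reagents that add atoms: N,N-dimethylformamide CN(C)C=O
Why: Directed ortho-lithiation at the C–H between Br and OBn (the two such sites are equivalent by symmetry) and formylation with DMF; −78 °C suppresses benzyne formation and benzylic metalation.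

Step 10
Reactants: 11 2,4,6-tris(benzyloxy)phenol; 18 2,4-bis(benzyloxy)-6-bromo-3-(methoxymethoxy)benzaldehyde
Product: 19 2,4-bis(benzyloxy)-3-(methoxymethoxy)-6-[2,4,6-tris(benzyloxy)phenoxy]benzaldehyde
Conditions: CuI (10 mol %), picolinic acid (20 mol %), K3PO4, degassed DMSO, 90 °C, Ar
Reagents that add atoms: none
Why: Ullmann-type diaryl ether synthesis; the bromide is activated by the ortho-formyl group and the Cu/picolinate system accepts di-ortho-substituted phenols.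

Step 11
Reactants: 19 2,4-bis(benzyloxy)-3-(methoxymethoxy)-6-[2,4,6-tris(benzyloxy)phenoxy]benzaldehyde
Product: 21 2,4-bis(benzyloxy)-3-(methoxymethoxy)-6-[2,4,6-tris(benzyloxy)phenoxy]phenol, via aryl formate 20 (not isolated)
Conditions: mCPBA (1.3 equiv), CH2Cl2, 0 °C → rt; then K2CO3 (cat.), MeOH/THF, rt
Reagents that add atoms: mCPBA OOC(=O)c1cccc(Cl)c1
Why: Baeyer–Villiger oxidation of a 2,6-dioxygenated benzaldehyde (aryl migration) installs the fifth oxygen of ring B; MOM, benzyl and diaryl ethers are inert.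

Step 12
Reactants: 21 2,4-bis(benzyloxy)-3-(methoxymethoxy)-6-[2,4,6-tris(benzyloxy)phenoxy]phenol
Product: 22 1,3,4-tris(benzyloxy)-2-(methoxymethoxy)-5-[2,4,6-tris(benzyloxy)phenoxy]benzene
Conditions: BnBr, K2CO3, DMF, 50 °C
Reagents that add atoms: benzyl bromide BrCc1ccccc1
Why: Williamson etherification caps the new phenol so it cannot compete in the later couplings.

Step 13
Reactants: 22 1,3,4-tris(benzyloxy)-2-(methoxymethoxy)-5-[2,4,6-tris(benzyloxy)phenoxy]benzene
Product: 23 2,3,6-tris(benzyloxy)-4-[2,4,6-tris(benzyloxy)phenoxy]phenol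
Conditions: conc. HCl (cat.), MeOH/THF, 50 °C
Reagents that add atoms: none
Why: Acid-catalysed acetal exchange removes only the MOM group and frees the di-ortho-benzyloxy phenol of ring B.

Step 14
Reactants: 23 2,3,6-tris(benzyloxy)-4-[2,4,6-tris(benzyloxy)phenoxy]phenol; 13 4-bromo-2,6-bis(benzyloxy)benzaldehyde
Product: 24 2,6-bis(benzyloxy)-4-{2,3,6-tris(benzyloxy)-4-[2,4,6-tris(benzyloxy)phenoxy]phenoxy}benzaldehyde
Conditions: CuI (10 mol %), picolinic acid (20 mol %), K3PO4, DMSO, 90 °C, Ar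
Reagents that add atoms: none
Why: Ullmann-type coupling of the hindered phenol with an unhindered aryl bromide activated by the para-formyl group.

Step 15
Reactants: 24 2,6-bis(benzyloxy)-4-{2,3,6-tris(benzyloxy)-4-[2,4,6-tris(benzyloxy)phenoxy]phenoxy}benzaldehyde
Product: 26 2,6-bis(benzyloxy)-4-{2,3,6-tris(benzyloxy)-4-[2,4,6-tris(benzyloxy)phenoxy]phenoxy}phenol, via aryl formate 25 (not isolated)
Conditions: mCPBA, CH2Cl2, 0 °C → rt; then K2CO3 (cat.), MeOH/THF, rt
Reagents that add atoms: mCPBA OOC(=O)c1cccc(Cl)c1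
Why: Baeyer–Villiger oxidation of the 2,6-dialkoxybenzaldehyde unmasks the hindered ring-C phenol.

Step 16
Reactants: 26 2,6-bis(benzyloxy)-4-{2,3,6-tris(benzyloxy)-4-[2,4,6-tris(benzyloxy)phenoxy]phenoxy}phenol; 13 4-bromo-2,6-bis(benzyloxy)benzaldehyde
Product: 27 2,6-bis(benzyloxy)-4-(2,6-bis(benzyloxy)-4-{2,3,6-tris(benzyloxy)-4-[2,4,6-tris(benzyloxy)phenoxy]phenoxy}phenoxy)benzaldehyde
Conditions: CuI (10 mol %), picolinic acid (20 mol %), K3PO4, DMSO, 90 °C, Ar
Reagents that add atoms: none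
Why: The same Ullmann-type coupling as step 14 attaches ring D.

Step 17
Reactants: 27 2,6-bis(benzyloxy)-4-(2,6-bis(benzyloxy)-4-{2,3,6-tris(benzyloxy)-4-[2,4,6-tris(benzyloxy)phenoxy]phenoxy}phenoxy)benzaldehyde
Product: 29 2,6-bis(benzyloxy)-4-(2,6-bis(benzyloxy)-4-{2,3,6-tris(benzyloxy)-4-[2,4,6-tris(benzyloxy)phenoxy]phenoxy}phenoxy)phenol, via aryl formate 28 (not isolated)
Conditions: mCPBA, CH2Cl2, 0 °C → rt; then K2CO3 (cat.), MeOH/THF, rt
Reagents that add atoms: mCPBA OOC(=O)c1cccc(Cl)c1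
Why: Baeyer–Villiger oxidation converts the ring-D formyl group into the central hydroxyl of the pyrogallol unit.

Step 18
Reactants: 29 2,6-bis(benzyloxy)-4-(2,6-bis(benzyloxy)-4-{2,3,6-tris(benzyloxy)-4-[2,4,6-tris(benzyloxy)phenoxy]phenoxy}phenoxy)phenol
Product: 30 5-{2,6-dihydroxy-4-[2,3,6-trihydroxy-4-(2,4,6-trihydroxyphenoxy)phenoxy]phenoxy}benzene-1,2,3-triol (target)
Conditions: H2 (1 atm), 10% Pd/C, THF/MeOH, rt; filtered and concentrated under Ar
Reagents that add atoms: none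
Why: Catalytic hydrogenolysis cleaves all ten benzyl ethers while diaryl ethers are untouched, giving the free polyphenol without acidic or oxidising reagents.

## Compound list

1 | diethyl malonate | CCOC(=O)CC(=O)OCC | starting material
2 | diethyl 3-oxopentanedioate (diethyl acetonedicarboxylate) | CCOC(=O)CC(=O)CC(=O)OCC | starting material
3 | triethyl 2,4-dioxopentane-1,3,5-tricarboxylate | CCOC(=O)CC(=O)C(C(=O)OCC)C(=O)CC(=O)OCC | intermediate (not isolated)
4 | diethyl 2,4,6-trihydroxybenzene-1,3-dicarboxylate | CCOC(=O)c1c(O)cc(O)c(C(=O)OCC)c1O | intermediate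
5 | 2,4,6-trihydroxybenzene-1,3-dicarboxylic acid | OC(=O)c1c(O)cc(O)c(C(=O)O)c1O | intermediate (not isolated)
6 | phloroglucinol (benzene-1,3,5-triol) | Oc1cc(O)cc(O)c1 | intermediate
7 | N,N-dimethyl-(2,4,6-trihydroxybenzylidene)iminium chloride | C[N+](C)=Cc1c(O)cc(O)cc1O.[Cl-] | intermediate (not isolated)
8 | 2,4,6-trihydroxybenzaldehyde | O=Cc1c(O)cc(O)cc1O | intermediate
9 | 2,4,6-tris(benzyloxy)benzaldehyde | O=Cc1c(OCc2ccccc2)cc(OCc2ccccc2)cc1OCc1ccccc1 | intermediate
10 | 2,4,6-tris(benzyloxy)phenyl formate | O=COc1c(OCc2ccccc2)cc(OCc2ccccc2)cc1OCc1ccccc1 | intermediate (not isolated)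
11 | 2,4,6-tris(benzyloxy)phenol | Oc1c(OCc2ccccc2)cc(OCc2ccccc2)cc1OCc1ccccc1 | intermediate
12 | 4-bromo-2,6-difluorobenzaldehyde | O=Cc1c(F)cc(Br)cc1F | starting material
13 | 4-bromo-2,6-bis(benzyloxy)benzaldehyde | O=Cc1c(OCc2ccccc2)cc(Br)cc1OCc1ccccc1 | intermediate
14 | 4-bromo-2,6-bis(benzyloxy)phenyl formate | O=COc1c(OCc2ccccc2)cc(Br)cc1OCc1ccccc1 | intermediate (not isolated)
15 | 4-bromo-2,6-bis(benzyloxy)phenol | Oc1c(OCc2ccccc2)cc(Br)cc1OCc1ccccc1 | intermediate
16 | 1,3-bis(benzyloxy)-5-bromo-2-(methoxymethoxy)benzene | COCOc1c(OCc2ccccc2)cc(Br)cc1OCc1ccccc1 | intermediate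
17 | [2,4-bis(benzyloxy)-6-bromo-3-(methoxymethoxy)phenyl]lithium | [Li]c1c(Br)cc(OCc2ccccc2)c(OCOC)c1OCc1ccccc1 | intermediate (not isolated)
18 | 2,4-bis(benzyloxy)-6-bromo-3-(methoxymethoxy)benzaldehyde | O=Cc1c(Br)cc(OCc2ccccc2)c(OCOC)c1OCc1ccccc1 | intermediate
19 | 2,4-bis(benzyloxy)-3-(methoxymethoxy)-6-[2,4,6-tris(benzyloxy)phenoxy]benzaldehyde | O=Cc1c(Oc2c(OCc3ccccc3)cc(OCc3ccccc3)cc2OCc2ccccc2)cc(OCc2ccccc2)c(OCOC)c1OCc1ccccc1 | intermediate
20 | 2,4-bis(benzyloxy)-3-(methoxymethoxy)-6-[2,4,6-tris(benzyloxy)phenoxy]phenyl formate | O=COc1c(Oc2c(OCc3ccccc3)cc(OCc3ccccc3)cc2OCc2ccccc2)cc(OCc2ccccc2)c(OCOC)c1OCc1ccccc1 | intermediate (not isolated)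
21 | 2,4-bis(benzyloxy)-3-(methoxymethoxy)-6-[2,4,6-tris(benzyloxy)phenoxy]phenol | Oc1c(Oc2c(OCc3ccccc3)cc(OCc3ccccc3)cc2OCc2ccccc2)cc(OCc2ccccc2)c(OCOC)c1OCc1ccccc1 | intermediate
22 | 1,3,4-tris(benzyloxy)-2-(methoxymethoxy)-5-[2,4,6-tris(benzyloxy)phenoxy]benzene | COCOc1c(OCc2ccccc2)cc(Oc2c(OCc3ccccc3)cc(OCc3ccccc3)cc2OCc2ccccc2)c(OCc2ccccc2)c1OCc1ccccc1 | intermediate
23 | 2,3,6-tris(benzyloxy)-4-[2,4,6-tris(benzyloxy)phenoxy]phenol | Oc1c(OCc2ccccc2)cc(Oc2c(OCc3ccccc3)cc(OCc3ccccc3)cc2OCc2ccccc2)c(OCc2ccccc2)c1OCc1ccccc1 | intermediate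
24 | 2,6-bis(benzyloxy)-4-{2,3,6-tris(benzyloxy)-4-[2,4,6-tris(benzyloxy)phenoxy]phenoxy}benzaldehyde | O=Cc1c(OCc2ccccc2)cc(Oc2c(OCc3ccccc3)cc(Oc3c(OCc4ccccc4)cc(OCc4ccccc4)cc3OCc3ccccc3)c(OCc3ccccc3)c2OCc2ccccc2)cc1OCc1ccccc1 | intermediate
25 | 2,6-bis(benzyloxy)-4-{2,3,6-tris(benzyloxy)-4-[2,4,6-tris(benzyloxy)phenoxy]phenoxy}phenyl formate | O=COc1c(OCc2ccccc2)cc(Oc2c(OCc3ccccc3)cc(Oc3c(OCc4ccccc4)cc(OCc4ccccc4)cc3OCc3ccccc3)c(OCc3ccccc3)c2OCc2ccccc2)cc1OCc1ccccc1 | intermediate (not isolated)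
26 | 2,6-bis(benzyloxy)-4-{2,3,6-tris(benzyloxy)-4-[2,4,6-tris(benzyloxy)phenoxy]phenoxy}phenol | Oc1c(OCc2ccccc2)cc(Oc2c(OCc3ccccc3)cc(Oc3c(OCc4ccccc4)cc(OCc4ccccc4)cc3OCc3ccccc3)c(OCc3ccccc3)c2OCc2ccccc2)cc1OCc1ccccc1 | intermediate
27 | 2,6-bis(benzyloxy)-4-(2,6-bis(benzyloxy)-4-{2,3,6-tris(benzyloxy)-4-[2,4,6-tris(benzyloxy)phenoxy]phenoxy}phenoxy)benzaldehyde | O=Cc1c(OCc2ccccc2)cc(Oc2c(OCc3ccccc3)cc(Oc3c(OCc4ccccc4)cc(Oc4c(OCc5ccccc5)cc(OCc5ccccc5)cc4OCc4ccccc4)c(OCc4ccccc4)c3OCc3ccccc3)cc2OCc2ccccc2)cc1OCc1ccccc1 | intermediate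
28 | 2,6-bis(benzyloxy)-4-(2,6-bis(benzyloxy)-4-{2,3,6-tris(benzyloxy)-4-[2,4,6-tris(benzyloxy)phenoxy]phenoxy}phenoxy)phenyl formate | O=COc1c(OCc2ccccc2)cc(Oc2c(OCc3ccccc3)cc(Oc3c(OCc4ccccc4)cc(Oc4c(OCc5ccccc5)cc(OCc5ccccc5)cc4OCc4ccccc4)c(OCc4ccccc4)c3OCc3ccccc3)cc2OCc2ccccc2)cc1OCc1ccccc1 | intermediate (not isolated)
29 | 2,6-bis(benzyloxy)-4-(2,6-bis(benzyloxy)-4-{2,3,6-tris(benzyloxy)-4-[2,4,6-tris(benzyloxy)phenoxy]phenoxy}phenoxy)phenol | Oc1c(OCc2ccccc2)cc(Oc2c(OCc3ccccc3)cc(Oc3c(OCc4ccccc4)cc(Oc4c(OCc5ccccc5)cc(OCc5ccccc5)cc4OCc4ccccc4)c(OCc4ccccc4)c3OCc3ccccc3)cc2OCc2ccccc2)cc1OCc1ccccc1 | intermediate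
30 | 5-{2,6-dihydroxy-4-[2,3,6-trihydroxy-4-(2,4,6-trihydroxyphenoxy)phenoxy]phenoxy}benzene-1,2,3-triol (CNP0018315.0) | Oc1cc(O)c(Oc2cc(O)c(Oc3cc(O)c(Oc4cc(O)c(O)c(O)c4)c(O)c3)c(O)c2O)c(O)c1 | target

## Step count and risks

Total steps: 18. Longest linear sequence: 14 steps (1 → 4 → 6 → 8 → 9 → 11 → 19 → 21 → 22 → 23 → 24 → 26 → 27 → 29 → 30, i.e. steps 1–5 and 10–18). The monomer branch (12 → 13 → 15 → 16 → 18, steps 6–9) joins at step 10, and 13 is re-used in steps 14 and 16.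

Three steps most likely to fail:

Step 10 (first diaryl ether: an oxidation-prone, di-ortho-substituted phenol with an ortho-substituted bromide under Cu catalysis). The fallback replaces the copper coupling by an uncatalysed SNAr on the corresponding aryl fluoride and sets out from 16. Bromine–lithium exchange (n-BuLi, THF, −78 °C) gives [3,5-bis(benzyloxy)-4-(methoxymethoxy)phenyl]lithium F9, which is fluorinated with N-fluorobenzenesulfonimide to 1,3-bis(benzyloxy)-5-fluoro-2-(methoxymethoxy)benzene F10. Deprotonation between F and OBn (LDA, −78 °C) gives [2,4-bis(benzyloxy)-6-fluoro-3-(methoxymethoxy)phenyl]lithium F11, and a DMF quench gives 2,4-bis(benzyloxy)-6-fluoro-3-(methoxymethoxy)benzaldehyde F12. The phenoxide of 11 (Cs2CO3, DMSO, 100 °C, no copper) displaces the ortho-formyl-activated fluoride, and the route is rejoined at 19.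

Step 9 (LDA metalation next to bromine in the presence of benzyl ethers; risk of benzyne formation, halogen migration or benzylic deprotonation). The fallback uses electrophilic instead of anionic formylation and sets out from 15. Acetylation (Ac2O, pyridine) gives 4-bromo-2,6-bis(benzyloxy)phenyl acetate F5. Vilsmeier–Haack reaction (POCl3, DMF, 80 °C) attacks the position ortho to one and para to the other benzyloxy group, which is unique by symmetry, and gives via the N,N-dimethyliminium chloride F6 the aldehyde 2,6-bis(benzyloxy)-4-bromo-3-formylphenyl acetate F7. Methanolysis (K2CO3, MeOH) gives 2,4-bis(benzyloxy)-6-bromo-3-hydroxybenzaldehyde F8, and MOM protection (NaH, MOMCl) rejoins the route at 18.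

Step 1 (crossed Claisen/Dieckmann annulation; self-condensation of the keto diester 2 competes with the cross reaction). The fallback replaces the two-component [3+3] annulation by a one-component assembly of three malonate units, which has no cross-selectivity problem, and sets out from 1. Compound 1 alone (3 equiv, NaOEt 1 equiv each, EtOH removed, neat 140–145 °C, then 2 M HCl) undergoes two successive Claisen condensations through triethyl 2-oxopropane-1,1,3-tricarboxylate F1 and tetraethyl 2,4-dioxopentane-1,1,3,5-tetracarboxylate F2 (neither isolated). Dieckmann closure then gives triethyl 2,4,6-trihydroxybenzene-1,3,5-tricarboxylate F3. Saponification (aq. KOH, reflux) gives 2,4,6-trihydroxybenzene-1,3,5-tricarboxylic acid F4, which decarboxylates on acidification and warming, and the route is rejoined at 6.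

## Further compounds

F1 | step 1 | triethyl 2-oxopropane-1,1,3-tricarboxylate | CCOC(=O)CC(=O)C(C(=O)OCC)C(=O)OCC
F2 | step 1 | tetraethyl 2,4-dioxopentane-1,1,3,5-tetracarboxylate | CCOC(=O)CC(=O)C(C(=O)OCC)C(=O)C(C(=O)OCC)C(=O)OCC
F3 | step 1 | triethyl 2,4,6-trihydroxybenzene-1,3,5-tricarboxylate | CCOC(=O)c1c(O)c(C(=O)OCC)c(O)c(C(=O)OCC)c1O
F4 | step 1 | 2,4,6-trihydroxybenzene-1,3,5-tricarboxylic acid | OC(=O)c1c(O)c(C(=O)O)c(O)c(C(=O)O)c1O
F5 | step 9 | 4-bromo-2,6-bis(benzyloxy)phenyl acetate | CC(=O)Oc1c(OCc2ccccc2)cc(Br)cc1OCc1ccccc1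
F6 | step 9 | [3-acetoxy-2,4-bis(benzyloxy)-6-bromobenzylidene]dimethyliminium chloride | CC(=O)Oc1c(OCc2ccccc2)cc(Br)c(C=[N+](C)C)c1OCc1ccccc1.[Cl-]
F7 | step 9 | 2,6-bis(benzyloxy)-4-bromo-3-formylphenyl acetate | CC(=O)Oc1c(OCc2ccccc2)cc(Br)c(C=O)c1OCc1ccccc1
F8 | step 9 | 2,4-bis(benzyloxy)-6-bromo-3-hydroxybenzaldehyde | Oc1c(OCc2ccccc2)cc(Br)c(C=O)c1OCc1ccccc1
F9 | step 10 | [3,5-bis(benzyloxy)-4-(methoxymethoxy)phenyl]lithium | [Li]c1cc(OCc2ccccc2)c(OCOC)c(OCc2ccccc2)c1
F10 | step 10 | 1,3-bis(benzyloxy)-5-fluoro-2-(methoxymethoxy)benzene | COCOc1c(OCc2ccccc2)cc(F)cc1OCc1ccccc1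
F11 | step 10 | [2,4-bis(benzyloxy)-6-fluoro-3-(methoxymethoxy)phenyl]lithium | [Li]c1c(F)cc(OCc2ccccc2)c(OCOC)c1OCc1ccccc1
F12 | step 10 | 2,4-bis(benzyloxy)-6-fluoro-3-(methoxymethoxy)benzaldehyde | O=Cc1c(F)cc(OCc2ccccc2)c(OCOC)c1OCc1ccccc1
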